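Remark on the chemistry: the alkylation of enolate 3 is assumed to occur on the face cis to the neighbouring ester, as this enolate is known to do with reactive halides; the whole route depends on that facial outcome. Locants C1–C7 in the text are those of the target carbocycle: C1 is the quaternary carbinol carbon, C7 its exocyclic CH2O carbon, C2 and C6 the flanking carbinol carbons, C5 the benzoyloxy carbon, and C3/C4 the methylenes.

## Analysis of the target

Target 14 is a single cyclohexane ring with no fused or bridged partner. C1 is a quaternary carbinol carbon that carries the C7H2–O-benzoyl arm, C2 and C6 are free secondary carbinols on either side of it, C5 carries the second benzoate, and C3 and C4 are plain methylene groups. The four stereocentres C2, C1, C6 and C5 are contiguous and their oxygens alternate between the ring faces (C2–O down, C1–O up, C6–O down, C5–O up), so every neighbouring O/O pair is trans. In one chair all four ring oxygens are equatorial and C7 is axial; C7 therefore shields the axial approach to C5 from its own face. The benzoates are base-labile and can migrate to the neighbouring free hydroxyls, and the tertiary C1 carbinol cannot be corrected once set. The difficulties are the quaternary centre between two carbinol stereocentres, the 1,4-related C2 and C5 configurations, and five oxygens of which only those on C7 and C5 are acylated. The strategy rests on two features. First, C3 and C4 are the only ring carbons without oxygen and lie between the 1,4-related C2 and C5, so the ring is a cyclohexane-1,4-dione closed at C3–C4. Second, the anti C1/C6 diol is a tartaric acid unit in which C1 carries C7 in place of hydrogen and the two carboxyl carbons become C2 and C5.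

## Retrosynthetic reasoning

**14 ⇒ 13 (acetal C–O bonds).** The C1/C6 diol is unmasked last. While it is tied up as the isopropylidene acetal of 13, neither benzoate has a neighbouring free hydroxyl on C1 or C6 to migrate to. The forward step only has to hydrolyse a strained trans-fused acetal under mild acid.

**13 ⇒ 12 ⇒ 11 (C7–O acyl bond, then the benzyl ether).** The benzoate on C7 is put on after hydrogenolysis of the benzyl ether of 11. In diol 12 the primary C7 hydroxyl competes only with the C2 hydroxyl, which is secondary and sits next to the quaternary C1.

**11 ⇒ 10 (C2–H bond).** The C2 carbinol is traced to a ketone. A small hydride should enter axially, anti to the axial C7 arm on the adjacent C1, which gives the equatorial alcohol trans to the C1 oxygen. Keeping C2 as a ketone until here also keeps its oxygen out of the benzoylation at C5.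

**10 ⇒ 9 ⇒ 8 (C5–O bond with inversion, then the C5–H bond).** Direct reduction of the C5 carbonyl of 8 to the equatorial alcohol would need hydride from the face that the axial C7 arm on C1 shields, so it is not relied on. A bulky hydride is instead sent to the open face to give the axial alcohol 9, and the benzoate is introduced with inversion by Mitsunobu esterification. The same step sets C5 and places its acyl group, so no selective acylation between the C2 and C5 oxygens is needed.

**8 ⇒ 7 (C3–C4 bond, the key disconnection).** Cutting C3–C4 in the 1,4-dione 8 gives two methyl ketone arms on a trans-dioxolane, in the form of the bis(silyl enol ether) 7. This is the only ring bond whose cleavage removes no stereocentre and leaves a precursor that is one alkylation away from a tartrate. Forward, an anodic oxidative coupling has to join the two terminal CH2 carbons intramolecularly. The silyl groups are changed from trimethylsilyl to tert-butyldimethylsilyl so that 7 can be purified and survives the alcohol co-solvent.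

**7 ⇒ 6 (O–Si bonds).** Both enol ethers come from the diketone 6 by silylation at the methyl side. One acetyl has no other α-hydrogen; the other has only a hindered tertiary one.

**6 ⇒ 5 ⇒ 4 (C2–C3 and C4–C5 bonds).** The two methyl groups (later C3 and C4) are added to the carboxyl carbons of diester 4 through the bis-Weinreb amide 5, which stops the addition at the ketone stage.

**4 ⇒ 1 + 2 (C1–C7 bond).** The quaternary centre is made by alkylating the ester enolate of the commercial tartrate acetonide 1 with the chloromethyl ether 2. The untouched stereocentre (later C6) and the acetal ring direct the new bond so that the two esters stay trans. This gives both C1 and C6 in the absolute configuration of 14 from the L-tartrate series.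

## Alternatives that were turned down

**Alternative 1:** The C1–O and C2–O bonds are disconnected to an alkene. The allylic epoxide A1 would be made from the conjugated dienyl alcohol A2 by Sharpless epoxidation (Ti(OiPr)4, an L-(+)-tartrate ester, t-BuOOH), with the C7 hydroxyl directing the oxidant to the C1=C2 alkene.
- For it: the reaction is catalytic and reagent-controlled, and one step fixes C1 and, after trans opening at C2, also C2. On precedent for the key step it is clearly stronger than the chosen route.
- Against it: A2 is a 2-substituted cyclohexa-1,3-diene that aromatises and dimerises easily. A1 is a tertiary vinyl oxirane that the Lewis-acidic titanium medium can open at the allylic C1 or in the SN2' sense.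
- Only two of the four stereocentres are then in place. The C5 and C6 oxygens must still be added across the remaining C5=C6 alkene on the face opposite to the C1 oxygen, against hydroxyl direction, and opened regioselectively, with extra protecting-group steps.
- Comparison: the chosen route takes C1 and C6 from one chiral-pool unit and leaves carbonyls at C2 and C5 as separate handles, at the price of one unprecedented ring closure.

**Alternative 2:** The C1–C2 bond is cut in a [3,3] sense. The cyclohexene acid A3 would arise from the ido-configured six-membered lactone A4, which carries an (E)-2-(benzyloxy)vinyl group on the ring-oxygen carbon. Enolisation and O-silylation of A4 are followed by an Ireland–Claisen shift through a boat transition state; C1–C2 forms and the ring O–C4 bond breaks.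
- For it: ring contractions of this kind are a known reaction class, every stereocentre is tied to a hexose, and C1 and C2 are created with chirality transfer. On precedent it is stronger than the chosen key step.
- Against it: A4 needs a long carbohydrate sequence (inversion into the ido series, chain extension to the E enol ether, three kinds of ether protection).
- After A3 the carboxyl must be reduced to C7H2OH, the C3=C4 alkene saturated, four benzyl-type ethers removed and two of five hydroxyls benzoylated selectively. The C2 configuration also depends on the enol ether geometry and on boat versus chair.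
- Comparison: the chosen route reaches 14 in eleven steps from a commercial C4 unit and installs the C5 benzoate in the step that sets C5.

**Alternative 3:** The C1–C6 bond is cut. The 2-methylene-3-hydroxycyclohexanone A5 would come from the keto aldehyde A6, itself a few steps from a chiral-pool α-amino acid, by an intramolecular Morita–Baylis–Hillman reaction. PBu3 adds to the vinyl ketone, the resulting enolate carbon (C1) attacks the aldehyde (C6), and the phosphine is lost.
- For it: it is the shortest way to the ring, catalytic, of a known reaction class, and the C5 benzoate is present from the start. On step count to the carbocycle and on precedent it is stronger than the chosen route.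
- Against it: the only stereocentre of A6 is α to an aldehyde and carries an acyloxy group, so it can epimerise under the nucleophilic conditions, and the benzoate can shift to the new C6 alkoxide. The C6 configuration is under weak 1,2-control.
- C1 and C2 must afterwards be made from an electron-poor exocyclic enone (dihydroxylation anti to the C6 hydroxyl, ketone reduction trans to the C1 oxygen), two further stereocentres under substrate control on a flexible ring.
- Comparison: the chosen route fixes the quaternary C1 and C6 before ring closure, and its ring closure forms no stereocentre.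

Key step: step 5

## Route

**Step 1**
Reactants: 1 dimethyl (4R,5R)-2,2-dimethyl-1,3-dioxolane-4,5-dicarboxylate; 2 benzyl chloromethyl ether
Product: 4 dimethyl (4R,5R)-4-[(benzyloxy)methyl]-2,2-dimethyl-1,3-dioxolane-4,5-dicarboxylate, via lithium ester enolate 3 (not isolated)
Conditions: LiN(i-Pr)2, THF/HMPA, −78 °C; then 2, −78 → −50 °C; AcOH quench at −78 °C
Reagents that add atoms: none
Why: Seebach-type α-alkylation of the tartrate acetonide ester enolate with a reactive α-chloro ether (SN2 at CH2); the enolate survives at −78 °C because the ring C–O bond beta to it lies near the nodal plane of the enolate π system. The C1–C7 bond should form on the face cis to the neighbouring ester, so the two esters stay trans and C7 takes the place of the former hydrogen (4R); the minor cis-diester is removed by chromatography.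

**Step 2**
Reactants: 4 dimethyl (4R,5R)-4-[(benzyloxy)methyl]-2,2-dimethyl-1,3-dioxolane-4,5-dicarboxylate
Product: 5 (4R,5R)-4-[(benzyloxy)methyl]-N4,N5-dimethoxy-N4,N5,2,2-tetramethyl-1,3-dioxolane-4,5-dicarboxamide
Conditions: MeNH(OMe)·HCl, i-PrMgCl, THF, −20 → 0 °C
Reagents that add atoms: N,O-dimethylhydroxylamine hydrochloride, CNOC.Cl
Why: Ester to Weinreb amide exchange by the chloromagnesium amide formed in the flask; both ester carbonyls are activated by their α-oxygen. The weakly basic amide should not deprotonate the remaining ring C–H, so the trans arrangement is kept.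

**Step 3**
Reactants: 5 (4R,5R)-4-[(benzyloxy)methyl]-N4,N5-dimethoxy-N4,N5,2,2-tetramethyl-1,3-dioxolane-4,5-dicarboxamide
Product: 6 1,1'-{(4R,5R)-4-[(benzyloxy)methyl]-2,2-dimethyl-1,3-dioxolane-4,5-diyl}diethanone
Conditions: MeMgBr, THF, 0 °C; cold aq. NH4Cl
Reagents that add atoms: methylmagnesium bromide, C[Mg]Br
Why: Weinreb ketone synthesis: each amide takes up one methyl group to a stable magnesium chelate that collapses to the methyl ketone only on work-up, so no tertiary alcohol forms. The two new methyl carbons are the later C3 and C4.

**Step 4**
Reactants: 6 1,1'-{(4R,5R)-4-[(benzyloxy)methyl]-2,2-dimethyl-1,3-dioxolane-4,5-diyl}diethanone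
Product: 7 (4R,5R)-4-[(benzyloxy)methyl]-4,5-bis{1-[(tert-butyldimethylsilyl)oxy]ethenyl}-2,2-dimethyl-1,3-dioxolane
Conditions: TBSOTf, Et3N, CH2Cl2, −78 → 0 °C
Reagents that add atoms: tert-butyldimethylsilyl trifluoromethanesulfonate, CC(C)(C)[Si](C)(C)OS(=O)(=O)C(F)(F)F
Why: Soft enolisation of methyl ketones with a silyl triflate and a tertiary amine: O-silylation is followed by proton loss from the unhindered methyl group. The acetyl on the quaternary carbon has no other α-hydrogen and the tertiary α-alkoxy C–H next to the other acetyl is hindered, so both enol ethers should be terminal and no stereocentre is touched.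

**Step 5**
Reactants: 7 (4R,5R)-4-[(benzyloxy)methyl]-4,5-bis{1-[(tert-butyldimethylsilyl)oxy]ethenyl}-2,2-dimethyl-1,3-dioxolane
Product: 8 (3aR,7aR)-3a-[(benzyloxy)methyl]-2,2-dimethyltetrahydro-1,3-benzodioxole-4,7-dione (trans-fused)
Conditions: constant-current electrolysis, undivided cell, reticulated vitreous carbon anode, Pt cathode, 0.1 M LiClO4, CH2Cl2/MeOH 4:1, 2,6-lutidine, 5 mM substrate, rt, 2.2 F/mol
Reagents that add atoms: none
Why: Proposed new method: the anode removes one electron from one silyl enol ether of 7; the radical cation is attacked at its CH2 terminus (C3) by the CH2 terminus (C4) of the second, electron-rich enol ether, which forms the C3–C4 bond and leaves a silyloxy-stabilised radical at one carbonyl carbon and a silyloxocarbenium ion at the other. The radical is oxidised at once at the anode and methanol takes both silyl groups (2,6-lutidine takes the protons, which are reduced to H2 at the cathode), so that the 1,4-dione 8 is released. The closest known reaction types are the anodic and (NH4)2Ce(NO3)6-mediated oxidative couplings of silyl enol ethers to 1,4-diketones and the anodic cyclisations of enol ether radical cations onto tethered electron-rich alkenes; a closure in which the tether runs through both carbonyl carbons has not been shown. The six-membered carbocycle closes in the 6-endo-trig mode with respect to both alkenes, preferred to 5-exo because bonding at the unsubstituted CH2 leaves an oxygen-stabilised radical or cation on the fully substituted carbon, whereas 5-exo would bond to that carbon and give a primary radical. The closure makes no new stereocentre: C1 and C6 are carried over from 7, and the trans-dioxolane holds the two enol ether arms gauche, within bonding distance. The step needs ring closure to be faster than solvent capture, desilylation or intermolecular coupling, which high dilution, low current density and the tethered electron-rich partner should secure; it also needs C6–H, now alpha to a ketone in a strained trans-fused ring, not to epimerise, which the buffered, nearly neutral medium should secure. The benzyl ether, the acetal and the product ketones are oxidised only at clearly higher potential than a silyl enol ether and should stay intact.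

**Step 6**
Reactants: 8 (3aR,7aR)-3a-[(benzyloxy)methyl]-2,2-dimethyltetrahydro-1,3-benzodioxole-4,7-dione
Product: 9 (3aR,7S,7aS)-3a-[(benzyloxy)methyl]-7-hydroxy-2,2-dimethylhexahydro-1,3-benzodioxol-4-one
Conditions: LiBH(s-Bu)3 (1.1 equiv), THF, −78 °C; then H2O
Reagents that add atoms: none
Why: Kinetically controlled ketone reduction with a bulky trialkylborohydride: the C5 carbonyl is the accessible one (the C2 carbonyl is flanked by the quaternary C1), and hydride should come from the face opposite the axial C7H2OBn group on C1, which is 1,3 to C5. This gives the axial (7S) alcohol, cis to C7, which is the configuration that step 7 inverts.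

**Step 7**
Reactants: 9 (3aR,7S,7aS)-3a-[(benzyloxy)methyl]-7-hydroxy-2,2-dimethylhexahydro-1,3-benzodioxol-4-one
Product: 10 (3aR,7R,7aS)-3a-[(benzyloxy)methyl]-2,2-dimethyl-4-oxohexahydro-1,3-benzodioxol-7-yl benzoate
Conditions: PhCO2H, PPh3, DIAD, toluene, 0 °C → rt
Reagents that add atoms: benzoic acid, O=C(O)c1ccccc1
Why: Mitsunobu esterification (SN2 with inversion): the axial oxyphosphonium group at C5 is displaced by benzoate from the unshielded face, which should give the equatorial (5R) benzoate trans to the C6 oxygen. The benzoyl group goes onto C5 without competition from any other hydroxyl.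

**Step 8**
Reactants: 10 (3aR,7R,7aS)-3a-[(benzyloxy)methyl]-2,2-dimethyl-4-oxohexahydro-1,3-benzodioxol-7-yl benzoate
Product: 11 (3aS,4R,7R,7aS)-3a-[(benzyloxy)methyl]-4-hydroxy-2,2-dimethylhexahydro-1,3-benzodioxol-7-yl benzoate
Conditions: NaBH4, MeOH/THF, −20 °C
Reagents that add atoms: none
Why: Borohydride reduction of a cyclohexanone by axial attack: the small hydride should add to the C2 carbonyl anti to the adjacent axial C7 arm and give the equatorial (2R) alcohol trans to the C1 oxygen. The benzoate is not reduced at this temperature.

**Step 9**
Reactants: 11 (3aS,4R,7R,7aS)-3a-[(benzyloxy)methyl]-4-hydroxy-2,2-dimethylhexahydro-1,3-benzodioxol-7-yl benzoate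
Product: 12 (3aS,4R,7R,7aS)-4-hydroxy-3a-(hydroxymethyl)-2,2-dimethylhexahydro-1,3-benzodioxol-7-yl benzoate
Conditions: H2 (1 atm), Pd/C, EtOAc, rt
Reagents that add atoms: none
Why: Hydrogenolysis of the benzyl ether over Pd/C; the benzoate, the acetal and the secondary alcohol are inert in a neutral aprotic solvent.

**Step 10**
Reactants: 12 (3aS,4R,7R,7aS)-4-hydroxy-3a-(hydroxymethyl)-2,2-dimethylhexahydro-1,3-benzodioxol-7-yl benzoate
Product: 13 [(3aS,4R,7R,7aS)-7-(benzoyloxy)-4-hydroxy-2,2-dimethylhexahydro-1,3-benzodioxol-3a-yl]methyl benzoate
Conditions: PhCOCl (1.05 equiv), pyridine, CH2Cl2, −20 → 0 °C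
Reagents that add atoms: benzoyl chloride, O=C(Cl)c1ccccc1
Why: Kinetically controlled acylation: the primary C7 hydroxyl should react well before the secondary C2 hydroxyl, which is flanked by the quaternary C1.

**Step 11**
Reactants: 13 [(3aS,4R,7R,7aS)-7-(benzoyloxy)-4-hydroxy-2,2-dimethylhexahydro-1,3-benzodioxol-3a-yl]methyl benzoate
Product: 14 [(1S,2R,5R,6S)-5-(benzoyloxy)-1,2,6-trihydroxycyclohexyl]methyl benzoate (CNP0264996.1)
Conditions: AcOH/H2O 4:1, 40 °C
Reagents that add atoms: none
Why: Acid-catalysed hydrolysis of an isopropylidene acetal; the trans-fused dioxolane is strained and should open under mild aqueous acid, where benzoyl migration to the freed C1 and C6 hydroxyls is slow.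

## Compound list

1 | dimethyl (4R,5R)-2,2-dimethyl-1,3-dioxolane-4,5-dicarboxylate (acetonide of dimethyl L-tartrate) | COC(=O)[C@@H]1OC(C)(C)O[C@H]1C(=O)OC | starting material
2 | benzyl chloromethyl ether | ClCOCc1ccccc1 | starting material
3 | lithium ester enolate of 1 | COC(=O)[C@@H]1OC(C)(C)OC1=C(OC)O[Li] | intermediate
4 | dimethyl (4R,5R)-4-[(benzyloxy)methyl]-2,2-dimethyl-1,3-dioxolane-4,5-dicarboxylate | COC(=O)[C@@H]1OC(C)(C)O[C@@]1(COCc2ccccc2)C(=O)OC | intermediate
5 | (4R,5R)-4-[(benzyloxy)methyl]-N4,N5-dimethoxy-N4,N5,2,2-tetramethyl-1,3-dioxolane-4,5-dicarboxamide | CON(C)C(=O)[C@@H]1OC(C)(C)O[C@@]1(COCc2ccccc2)C(=O)N(C)OC | intermediate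
6 | 1,1'-{(4R,5R)-4-[(benzyloxy)methyl]-2,2-dimethyl-1,3-dioxolane-4,5-diyl}diethanone | CC(=O)[C@@H]1OC(C)(C)O[C@@]1(COCc2ccccc2)C(C)=O | intermediate
7 | (4R,5R)-4-[(benzyloxy)methyl]-4,5-bis{1-[(tert-butyldimethylsilyl)oxy]ethenyl}-2,2-dimethyl-1,3-dioxolane | C=C(O[Si](C)(C)C(C)(C)C)[C@@H]1OC(C)(C)O[C@@]1(COCc2ccccc2)C(=C)O[Si](C)(C)C(C)(C)C | intermediate
8 | (3aR,7aR)-3a-[(benzyloxy)methyl]-2,2-dimethyltetrahydro-1,3-benzodioxole-4,7-dione, trans-fused | c1ccccc1COC[C@@]12OC(C)(C)O[C@H]1C(=O)CCC2=O | intermediate
9 | (3aR,7S,7aS)-3a-[(benzyloxy)methyl]-7-hydroxy-2,2-dimethylhexahydro-1,3-benzodioxol-4-one | c1ccccc1COC[C@@]12OC(C)(C)O[C@H]1[C@@H](O)CCC2=O | intermediate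
10 | (3aR,7R,7aS)-3a-[(benzyloxy)methyl]-2,2-dimethyl-4-oxohexahydro-1,3-benzodioxol-7-yl benzoate | c1ccccc1COC[C@@]12OC(C)(C)O[C@H]1[C@H](OC(=O)c3ccccc3)CCC2=O | intermediate
11 | (3aS,4R,7R,7aS)-3a-[(benzyloxy)methyl]-4-hydroxy-2,2-dimethylhexahydro-1,3-benzodioxol-7-yl benzoate | c1ccccc1COC[C@@]12OC(C)(C)O[C@H]1[C@H](OC(=O)c3ccccc3)CC[C@H]2O | intermediate
12 | (3aS,4R,7R,7aS)-4-hydroxy-3a-(hydroxymethyl)-2,2-dimethylhexahydro-1,3-benzodioxol-7-yl benzoate | OC[C@@]12OC(C)(C)O[C@H]1[C@H](OC(=O)c3ccccc3)CC[C@H]2O | intermediate
13 | [(3aS,4R,7R,7aS)-7-(benzoyloxy)-4-hydroxy-2,2-dimethylhexahydro-1,3-benzodioxol-3a-yl]methyl benzoate | O=C(OC[C@@]12OC(C)(C)O[C@H]1[C@H](OC(=O)c3ccccc3)CC[C@H]2O)c1ccccc1 | intermediate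
14 | [(1S,2R,5R,6S)-5-(benzoyloxy)-1,2,6-trihydroxycyclohexyl]methyl benzoate | O=C(OC[C@]1(O)[C@H](O)CC[C@@H](OC(=O)c2ccccc2)[C@@H]1O)c1ccccc1 | target

## Step count and least certain steps

Total step count: 11. Longest linear sequence: 11 steps (1 → 14).

**Step 5 (key step, new method).** The most likely failure is that the radical cation is intercepted before ring closure. It can be desilylated or captured by methanol, which returns the diketone or an α-methoxy ketone, or it can couple between molecules to oligomers. Base-induced epimerisation of the ring-fusion C–H in the product is a second risk.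

The fallback uses only known chemistry and runs from 5 to 8 by ring-closing metathesis. Amide 5 is treated with CH2=CHMgBr to give the bis(vinyl ketone) F1. Reduction with NaBH4/CeCl3·7H2O gives the bis-allylic diol F2 as carbinol epimers, which do not matter because both carbinols are oxidised again. The second-generation Grubbs catalyst in CH2Cl2 closes the trans-fused cyclohexenediol F3 with loss of ethene. Diimide (TsNHNH2, NaOAc) saturates the ring alkene without touching the benzyl ether and gives the diol F4. Dess–Martin periodinane buffered with NaHCO3 oxidises both carbinols and returns dione 8.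

**Step 1.** The alkylation may be slower than β-elimination of enolate 3 (opening of the dioxolane) on warming, and facial selectivity may be incomplete. Attack trans to the neighbouring ester would give the cis-diester, which cannot lead to a trans-fused ring.

The fallback runs from 1 to 5 and replaces the alkylation by a hydroxymethylation with lactone trapping. Enolate 3 is quenched at −78 °C with monomeric formaldehyde, a far faster electrophile. Only the adduct whose new CH2O group is cis to the neighbouring ester can close to the bicyclic lactone F5, which marks and purifies the required diastereomer. Aminolysis of the lactone and of the remaining methyl ester with MeNH(OMe)·HCl/i-PrMgCl gives the hydroxymethyl bis-amide F6. Neutral O-benzylation (2-benzyloxy-1-methylpyridinium triflate, MgO, PhCF3) returns 5.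

**Step 6.** Site selectivity between the two carbonyls may be poor, or both may be reduced.

The fallback runs from 8 to 11 and does not depend on stopping at mono-reduction. Excess LiBH(s-Bu)3 should reduce both carbonyls from the face opposite C7, giving the 4,7-diol F7 (C2 hydroxyl equatorial, C5 hydroxyl axial). A Mitsunobu reaction with PhCO2H, PPh3 and DIAD should then invert only the C5 carbinol, because the C2 carbinol is flanked by the quaternary C1 and is inert to SN2. This gives 11 directly.

**Step 7.** Elimination through the oxyphosphonium intermediate (antiperiplanar axial hydrogens on C4 and C6) may compete with substitution, or the hindered axial hydroxyl may be activated too slowly.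

The fallback runs from 9 to 10 and separates activation from displacement. Tf2O/pyridine at −40 °C converts 9 to the triflate F8, and CsO2CPh with 18-crown-6 in toluene, a weakly basic carboxylate, displaces it with inversion to give 10.

**Step 10.** Discrimination between the C7 and C2 hydroxyls may be incomplete (over-acylation), or the benzoyl group may shift from C7 to C2 under the basic conditions.

The fallback runs from 10 to 13 and avoids any selective acylation. The benzyl ether of 10 is oxidised directly to the benzoate with RuCl3·xH2O (cat.)/NaIO4 in CCl4/MeCN/H2O, giving the keto dibenzoate F9. NaBH4 at −20 °C then reduces the C2 carbonyl as in step 8 and gives 13.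

## Further compounds

F1 | step 5 | 1,1'-{(4R,5R)-4-[(benzyloxy)methyl]-2,2-dimethyl-1,3-dioxolane-4,5-diyl}bis(prop-2-en-1-one) | C=CC(=O)[C@@H]1OC(C)(C)O[C@@]1(COCc2ccccc2)C(=O)C=C
F2 | step 5 | 1,1'-{4-[(benzyloxy)methyl]-2,2-dimethyl-1,3-dioxolane-4,5-diyl}bis(prop-2-en-1-ol), ring carbons as in 5, carbinol epimers | C=CC(O)[C@@H]1OC(C)(C)O[C@@]1(COCc2ccccc2)C(O)C=C
F3 | step 5 | trans-fused 3a-[(benzyloxy)methyl]-2,2-dimethyl-3a,4,7,7a-tetrahydro-1,3-benzodioxole-4,7-diol, ring-fusion carbons as in 8, carbinol epimers | c1ccccc1COC[C@@]12OC(C)(C)O[C@H]1C(O)C=CC2O
F4 | step 5 | trans-fused 3a-[(benzyloxy)methyl]-2,2-dimethylhexahydro-1,3-benzodioxole-4,7-diol, ring-fusion carbons as in 8, carbinol epimers | c1ccccc1COC[C@@]12OC(C)(C)O[C@H]1C(O)CCC2O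
F5 | step 1 | methyl (3aR,6aR)-2,2-dimethyl-6-oxotetrahydrofuro[3,4-d][1,3]dioxole-3a-carboxylate | O=C1OC[C@@]2(C(=O)OC)OC(C)(C)O[C@@H]12
F6 | step 1 | (4R,5R)-4-(hydroxymethyl)-N4,N5-dimethoxy-N4,N5,2,2-tetramethyl-1,3-dioxolane-4,5-dicarboxamide | CON(C)C(=O)[C@@H]1OC(C)(C)O[C@@]1(CO)C(=O)N(C)OC
F7 | step 6 | (3aS,4R,7S,7aS)-3a-[(benzyloxy)methyl]-2,2-dimethylhexahydro-1,3-benzodioxole-4,7-diol | c1ccccc1COC[C@@]12OC(C)(C)O[C@H]1[C@@H](O)CC[C@H]2O
F8 | step 7 | (3aR,7S,7aS)-3a-[(benzyloxy)methyl]-2,2-dimethyl-4-oxohexahydro-1,3-benzodioxol-7-yl trifluoromethanesulfonate | c1ccccc1COC[C@@]12OC(C)(C)O[C@H]1[C@@H](OS(=O)(=O)C(F)(F)F)CCC2=O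
F9 | step 10 | [(3aR,7R,7aS)-7-(benzoyloxy)-2,2-dimethyl-4-oxohexahydro-1,3-benzodioxol-3a-yl]methyl benzoate | O=C(OC[C@@]12OC(C)(C)O[C@H]1[C@H](OC(=O)c3ccccc3)CCC2=O)c1ccccc1
A1 | alternative 1 | (7-oxabicyclo[4.1.0]hept-2-en-1-yl)methanol, the C1,C2-epoxide of A2 with the oxirane oxygen on the face of the later C1 hydroxyl | OC[C@]1(O2)[C@@H]2CCC=C1
A2 | alternative 1 | (cyclohexa-1,5-dien-1-yl)methanol | OCC1=CCCC=C1
A3 | alternative 2 | 1,2,6-tris(benzyloxy)-5-[(4-methoxybenzyl)oxy]cyclohex-3-ene-1-carboxylic acid, configured as the target at C1, C2, C5 and C6 | OC(=O)[C@]1(OCc2ccccc2)[C@H](OCc2ccccc2)C=C[C@@H](OCc2ccc(OC)cc2)[C@@H]1OCc1ccccc1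
A4 | alternative 2 | ido-configured 3,4-bis(benzyloxy)-6-[(E)-2-(benzyloxy)ethenyl]-5-[(4-methoxybenzyl)oxy]tetrahydro-2H-pyran-2-one | O=C1O[C@@H](/C=C/OCc2ccccc2)[C@@H](OCc2ccc(OC)cc2)[C@H](OCc2ccccc2)[C@H]1OCc1ccccc1
A5 | alternative 3 | trans-2-hydroxy-3-methylidene-4-oxocyclohexyl benzoate | C=C1C(=O)CC[C@@H](OC(=O)c2ccccc2)[C@@H]1O
A6 | alternative 3 | (2R)-1,5-dioxohept-6-en-2-yl benzoate | C=CC(=O)CC[C@@H](OC(=O)c1ccccc1)C=O
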